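**Strategy.** The five-membered ring of the daucane core is disconnected at C2–C3 and C3–C4. C3 is the only methylene between the two carbinol carbons C2 and C4, so it is brought in as nitromethane, a one-carbon bis-nucleophile. One operation, a double nitroaldol addition, closes the cyclopentane onto a preformed cycloheptene, forms both bonds and sets the C2 and C4 carbinols; the nitro group is then removed. The precursor is a cycloheptene (C1, C5–C10) carrying the C1 methyl and formyl groups, a trans C5 isobutyryl group and a C6 silyl ether. It is assembled by Evans aldol, lactone-templated alkylation and ring-closing metathesis.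

Key step: step 12

Remark: atom labels are daucane labels used for every intermediate (C1 quaternary carbon with the angular methyl, C2 secondary carbinol, C3 CH2, C4 tertiary carbinol with isopropyl, C5 ring-fusion CH, C6 ester-bearing CH, C7 CH2, C8 methyl-bearing alkene carbon, C9 alkene CH, C10 CH2); CIP descriptors in names change where substituent priorities change, without any change in spatial arrangement.

Step 1
Reactants: 1 (R)-4-benzyl-1,3-oxazolidin-2-one; 2 methyl 4-chloro-4-oxobutanoate
Product: 3 methyl 4-[(4R)-4-benzyl-2-oxo-1,3-oxazolidin-3-yl]-4-oxobutanoate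
Conditions: n-BuLi, THF, −78 °C; then 2, −78 → 0 °C
Reagents that add atoms: none
Why: N-acylation of the lithiated oxazolidinone by the acid chloride (attachment of an Evans auxiliary); the methyl ester is much less electrophilic and is not touched.

Step 2
Reactants: 3 methyl 4-[(4R)-4-benzyl-2-oxo-1,3-oxazolidin-3-yl]-4-oxobutanoate; 4 isobutyraldehyde
Product: 6 trans lactone imide (4R)-4-benzyl-3-{[(2S,3R)-5-oxo-2-(propan-2-yl)oxolan-3-yl]carbonyl}-1,3-oxazolidin-2-one, via syn-aldol hydroxy ester 5 (not isolated)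
Conditions: Bu2BOTf, iPr2NEt, CH2Cl2, 0 °C; 4, −78 → 0 °C; H2O2, MeOH, pH 7 buffer; then TsOH·H2O (cat.), CH2Cl2, 23 °C
Reagents that add atoms: none
Why: Evans boron-mediated syn-aldol reaction: the Z-boron enolate of the imide (the ester is not enolised) adds to the aldehyde through a chair transition state in which the (R)-benzyl auxiliary fixes C5 as R and the carbinol C4 as S, and acid then closes the γ-hydroxy ester to the trans γ-lactone.

Step 3
Reactants: 6 trans lactone imide
Product: 7 S-ethyl (2S,3R)-5-oxo-2-(propan-2-yl)oxolane-3-carbothioate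
Conditions: EtSH, n-BuLi, THF, 0 °C
Reagents that add atoms: ethanethiol (as its lithium thiolate), CCS
Why: Thiolate transacylation of the exocyclic imide carbonyl (auxiliary removal to a thioester), which is more electrophilic than the lactone carbonyl; C5 keeps the thermodynamically preferred trans arrangement.

Step 4
Reactants: 7 S-ethyl (2S,3R)-5-oxo-2-(propan-2-yl)oxolane-3-carbothioate
Product: 8 (2S,3R)-5-oxo-2-(propan-2-yl)oxolane-3-carbaldehyde
Conditions: Et3SiH, Pd/C (10 wt% Pd on carbon), acetone, 23 °C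
Reagents that add atoms: none
Why: Fukuyama reduction of a thioester to the aldehyde under neutral conditions, which avoids epimerisation at C5 and β-elimination of the lactone oxygen.

Step 5
Reactants: 8 (2S,3R)-5-oxo-2-(propan-2-yl)oxolane-3-carbaldehyde
Product: 9 homoallylic alcohol (4S,5S)-4-[(1S)-1-hydroxy-3-methylbut-3-en-1-yl]-5-(propan-2-yl)oxolan-2-one
Conditions: (−)-Ipc2BOMe, 2-methylallylmagnesium chloride, Et2O, −78 → 23 °C; then 8, −78 °C; H2O2, pH 7 buffer, MeOH, 0 °C
Reagents that add atoms: (−)-B-(2-methylallyl)diisopinocampheylborane, CC(=C)CB([C@@H]1C[C@@H]2C[C@H]([C@H]1C)C2(C)C)[C@@H]1C[C@@H]2C[C@H]([C@H]1C)C2(C)C, made in the flask from 2-methylallylmagnesium chloride, CC(=C)C[Mg]Cl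
Why: Brown asymmetric allylboration with the methallyl reagent: the borane derived from (+)-α-pinene delivers the methallyl group through a closed chair transition state to the si face of the aldehyde, which sets C6 as S under reagent control.

Step 6
Reactants: 9 homoallylic alcohol
Product: 10 (4R,5S)-4-[(1S)-1-{[tert-butyl(dimethyl)silyl]oxy}-3-methylbut-3-en-1-yl]-5-(propan-2-yl)oxolan-2-one
Conditions: TBSOTf, 2,6-lutidine, CH2Cl2, −78 °C
Reagents that add atoms: tert-butyldimethylsilyl triflate, CC(C)(C)[Si](C)(C)OS(=O)(=O)C(F)(F)F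
Why: Silylation of a secondary alcohol with a silyl triflate, run cold on the crude alcohol so that the hydroxyl cannot attack the lactone carbonyl (acyl migration between two γ-lactones).

Step 7
Reactants: 10 silyl ether lactone
Product: 11 (3R,4R,5S)-4-[(1S)-1-{[tert-butyl(dimethyl)silyl]oxy}-3-methylbut-3-en-1-yl]-3-methyl-5-(propan-2-yl)oxolan-2-one
Conditions: LiN(iPr)2, THF, −78 °C; MeI, −78 → −40 °C
Reagents that add atoms: iodomethane, CI
Why: α-Alkylation of the lactone lithium enolate, with iodomethane approaching anti to the C5 side chain; this centre is enolised again in the next step, so its configuration is not critical.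

Step 8
Reactants: 11 α-methyl lactone
Product: 12 (3R,4R,5S)-4-[(1S)-1-{[tert-butyl(dimethyl)silyl]oxy}-3-methylbut-3-en-1-yl]-3-methyl-5-(propan-2-yl)-3-(prop-2-en-1-yl)oxolan-2-one
Conditions: LiN(iPr)2, THF, DMPU, −78 °C; allyl bromide, −78 → −20 °C
Reagents that add atoms: allyl bromide, C=CCBr
Why: Second α-alkylation of the lactone enolate creates the quaternary centre C1: allyl bromide enters anti to the bulky C5 side chain (1,2-induction on the five-membered enolate), which places allyl trans and methyl cis to that chain, as the trans ring fusion requires.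

Step 9
Reactants: 12 α-allyl-α-methyl lactone
Product: 13 trans-fused lactone (3S,3aR,4S,8aR)-4-{[tert-butyl(dimethyl)silyl]oxy}-6,8a-dimethyl-3-(propan-2-yl)-3,3a,4,5,8,8a-hexahydro-1H-cyclohepta[c]furan-1-one
Conditions: (H2IMes)(PCy3)Cl2Ru=CHPh (second-generation Grubbs catalyst, 5 mol%), CH2Cl2 (0.005 M), 40 °C
Reagents that add atoms: none
Why: Ring-closing metathesis of the allyl and 2-methylallyl groups gives the seven-membered ring with the trisubstituted C8=C9 alkene and releases ethene; the two chains sit trans on adjacent lactone carbons, which the flexible cycloheptene accommodates as a trans-fused bicycle.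

Step 10
Reactants: 13 trans-fused lactone
Product: 14 diol (1S)-1-[(1R,2R,7S)-7-{[tert-butyl(dimethyl)silyl]oxy}-2-(hydroxymethyl)-2,5-dimethylcyclohept-4-en-1-yl]-2-methylpropan-1-ol
Conditions: LiAlH4, THF, 0 °C
Reagents that add atoms: none
Why: Hydride reduction of the γ-lactone to the 1,4-diol (C2 primary, C4 secondary); the silyl ether and the alkene are inert to LiAlH4 at 0 °C.

Step 11
Reactants: 14 diol
Product: 15 keto aldehyde (1R,6S,7S)-6-{[tert-butyl(dimethyl)silyl]oxy}-1,4-dimethyl-7-(2-methylpropanoyl)cyclohept-3-ene-1-carbaldehyde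
Conditions: (COCl)2, DMSO, CH2Cl2, −78 °C; Et3N, −78 → 0 °C
Reagents that add atoms: none
Why: Swern oxidation of both hydroxyls in one operation (both are activated before the base is added, so no lactol is trapped) gives the γ-keto aldehyde; C1 is quaternary and C5 already holds the more stable configuration, trans to both neighbours.

Step 12
Reactants: 15 keto aldehyde; 16 nitromethane
Product: 18 nitro diol (1R,2S,3R,3aS,4S,8aR)-4-{[tert-butyl(dimethyl)silyl]oxy}-6,8a-dimethyl-2-nitro-3-(propan-2-yl)-1,2,3,3a,4,5,8,8a-octahydroazulene-1,3-diol, via open-chain nitro alcohol 17 (not isolated)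
Conditions: MeNO2 (10 equiv), 1,1,3,3-tetramethylguanidine (0.3 equiv), THF, 0 → 23 °C; AcOH quench
Reagents that add atoms: none
Why: Proposed new method: the guanidine base converts nitromethane into its nitronate, which adds to the non-enolisable C2 aldehyde to give 17; the more substituted nitronate of 17 then attacks the C4 isobutyryl ketone, so that one carbon (C3) acts twice as nucleophile and forms C2–C3 and C3–C4. The closest known reactions are the double nitroaldol cyclisation of dialdehydes with nitromethane to cyclic 2-nitro-1,3-diols and the intramolecular nitroaldol addition of nitroalkyl ketones; the combination of an aldehyde and a hindered ketone in one sequence is not established. The five-membered ring closes in the 5-exo-trig mode onto the ketone carbonyl. All three new centres form reversibly (retro-nitroaldol at both bonds, nitronate protonation at C3), so they should settle under thermodynamic control on the trans-fused frame fixed by C1 and C5: at C4 the isopropyl group takes the face of H5 and the hydroxyl the face of the C6 arm and the angular methyl, the nitro group at C3 sits trans to isopropyl, and the C2 hydroxyl sits trans to the nitro group and to the C1 methyl. The step needs nitronate formation without ketone enolisation (which would epimerise C5 or expel the C6 silyloxy group); the acidity gap of about ten pKa units between nitromethane and the ketone, the catalytic amount of base and the excess of nitromethane secure this, and the trans relation of formyl and acyl groups on C1 and C5 holds both carbonyls within reach of C3.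

Step 13
Reactants: 18 nitro diol
Product: 19 diol (1S,3R,3aS,4S,8aR)-4-{[tert-butyl(dimethyl)silyl]oxy}-6,8a-dimethyl-3-(propan-2-yl)-1,2,3,3a,4,5,8,8a-octahydroazulene-1,3-diol
Conditions: Bu3SnH, AIBN, toluene, 110 °C
Reagents that add atoms: none
Why: Radical denitration of a secondary nitroalkane with tin hydride (stannyl radical adds to the nitro group, C–N homolysis, hydrogen transfer to the C3 radical); C3 becomes CH2, so its configuration is irrelevant, and the C3 radical has no alkene within reach on the trans-fused frame.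

Step 14
Reactants: 19 diol
Product: 20 (1S,3R,3aS,4S,8aR)-4-{[tert-butyl(dimethyl)silyl]oxy}-3-hydroxy-6,8a-dimethyl-3-(propan-2-yl)-1,2,3,3a,4,5,8,8a-octahydroazulen-1-yl acetate
Conditions: Ac2O, pyridine, DMAP (cat.), CH2Cl2, 0 → 23 °C
Reagents that add atoms: acetic anhydride, CC(=O)OC(C)=O
Why: DMAP-catalysed acetylation, selective for the secondary C2 hydroxyl over the tertiary C4 hydroxyl; it keeps the C2 hydroxyl out of the later esterification.

Step 15
Reactants: 20 C2 acetate silyl ether
Product: 21 (1S,3R,3aS,4S,8aR)-3,4-dihydroxy-6,8a-dimethyl-3-(propan-2-yl)-1,2,3,3a,4,5,8,8a-octahydroazulen-1-yl acetate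
Conditions: HF·pyridine, pyridine, THF, 0 → 23 °C
Reagents that add atoms: none
Why: Fluoride-mediated cleavage of the silyl ether under buffered conditions that leave the acetate, the tertiary alcohol and the alkene untouched.

Step 16
Reactants: 21 C6 alcohol; 22 4-acetoxybenzoic acid
Product: 23 (1S,3R,3aS,4S,8aR)-1-(acetyloxy)-3-hydroxy-6,8a-dimethyl-3-(propan-2-yl)-1,2,3,3a,4,5,8,8a-octahydroazulen-4-yl 4-(acetyloxy)benzoate
Conditions: DCC, DMAP, CH2Cl2, 23 °C
Reagents that add atoms: none
Why: Steglich esterification of the only secondary hydroxyl (C6); the tertiary C4 hydroxyl does not react and the phenol of the acid is masked as its acetate.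

Step 17
Reactants: 23 diacetate ester
Product: 24 (1S,3R,3aS,4S,8aR)-1,3-dihydroxy-6,8a-dimethyl-3-(propan-2-yl)-1,2,3,3a,4,5,8,8a-octahydroazulen-4-yl 4-hydroxybenzoate
Conditions: K2CO3, MeOH, 0 → 23 °C; aq. NH4Cl
Reagents that add atoms: none
Why: Base-catalysed methanolysis (transesterification) removes the phenolic acetate and the C2 acetate; the hindered C6 aroyl ester is deactivated once the phenol is deprotonated and should survive.

**Compound list**

1 | (R)-4-benzyl-1,3-oxazolidin-2-one | O=C1N[C@H](Cc2ccccc2)CO1 | starting material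
2 | methyl 4-chloro-4-oxobutanoate | COC(=O)CCC(Cl)=O | starting material
3 | methyl 4-[(4R)-4-benzyl-2-oxo-1,3-oxazolidin-3-yl]-4-oxobutanoate | COC(=O)CCC(=O)N1[C@H](Cc2ccccc2)COC1=O | intermediate
4 | isobutyraldehyde (2-methylpropanal) | CC(C)C=O | starting material
5 | syn-aldol hydroxy ester, methyl (3R,4S)-3-{[(4R)-4-benzyl-2-oxo-1,3-oxazolidin-3-yl]carbonyl}-4-hydroxy-5-methylhexanoate | COC(=O)C[C@H]([C@@H](O)C(C)C)C(=O)N1[C@H](Cc2ccccc2)COC1=O | intermediate (not isolated)
6 | (4R)-4-benzyl-3-{[(2S,3R)-5-oxo-2-(propan-2-yl)oxolan-3-yl]carbonyl}-1,3-oxazolidin-2-one | O=C1C[C@@H](C(=O)N2[C@H](Cc3ccccc3)COC2=O)[C@H](C(C)C)O1 | intermediate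
7 | S-ethyl (2S,3R)-5-oxo-2-(propan-2-yl)oxolane-3-carbothioate | O=C1C[C@@H](C(=O)SCC)[C@H](C(C)C)O1 | intermediate
8 | (2S,3R)-5-oxo-2-(propan-2-yl)oxolane-3-carbaldehyde | O=C1C[C@@H](C=O)[C@H](C(C)C)O1 | intermediate
9 | (4S,5S)-4-[(1S)-1-hydroxy-3-methylbut-3-en-1-yl]-5-(propan-2-yl)oxolan-2-one | O=C1C[C@@H]([C@@H](O)CC(C)=C)[C@H](C(C)C)O1 | intermediate
10 | (4R,5S)-4-[(1S)-1-{[tert-butyl(dimethyl)silyl]oxy}-3-methylbut-3-en-1-yl]-5-(propan-2-yl)oxolan-2-one | O=C1C[C@@H]([C@@H](O[Si](C)(C)C(C)(C)C)CC(C)=C)[C@H](C(C)C)O1 | intermediate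
11 | (3R,4R,5S)-4-[(1S)-1-{[tert-butyl(dimethyl)silyl]oxy}-3-methylbut-3-en-1-yl]-3-methyl-5-(propan-2-yl)oxolan-2-one (methyl trans to the C5 side chain) | C[C@@H]1[C@@H]([C@@H](O[Si](C)(C)C(C)(C)C)CC(C)=C)[C@H](C(C)C)OC1=O | intermediate
12 | (3R,4R,5S)-4-[(1S)-1-{[tert-butyl(dimethyl)silyl]oxy}-3-methylbut-3-en-1-yl]-3-methyl-5-(propan-2-yl)-3-(prop-2-en-1-yl)oxolan-2-one (allyl trans, methyl cis to the C5 side chain) | C=CC[C@]1(C)[C@@H]([C@@H](O[Si](C)(C)C(C)(C)C)CC(C)=C)[C@H](C(C)C)OC1=O | intermediate
13 | (3S,3aR,4S,8aR)-4-{[tert-butyl(dimethyl)silyl]oxy}-6,8a-dimethyl-3-(propan-2-yl)-3,3a,4,5,8,8a-hexahydro-1H-cyclohepta[c]furan-1-one (trans-fused) | CC1=CC[C@]2(C)[C@@H]([C@@H](O[Si](C)(C)C(C)(C)C)C1)[C@H](C(C)C)OC2=O | intermediate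
14 | (1S)-1-[(1R,2R,7S)-7-{[tert-butyl(dimethyl)silyl]oxy}-2-(hydroxymethyl)-2,5-dimethylcyclohept-4-en-1-yl]-2-methylpropan-1-ol | CC1=CC[C@@](C)(CO)[C@@H]([C@@H](O[Si](C)(C)C(C)(C)C)C1)[C@@H](O)C(C)C | intermediate
15 | (1R,6S,7S)-6-{[tert-butyl(dimethyl)silyl]oxy}-1,4-dimethyl-7-(2-methylpropanoyl)cyclohept-3-ene-1-carbaldehyde (key-step precursor) | CC1=CC[C@@](C)(C=O)[C@@H]([C@@H](O[Si](C)(C)C(C)(C)C)C1)C(=O)C(C)C | intermediate
16 | nitromethane | C[N+](=O)[O-] | starting material
17 | open-chain nitro alcohol, 1-[(1S,2R,7S)-7-{[tert-butyl(dimethyl)silyl]oxy}-2-[(1R)-1-hydroxy-2-nitroethyl]-2,5-dimethylcyclohept-4-en-1-yl]-2-methylpropan-1-one | CC1=CC[C@@](C)([C@@H](O)C[N+](=O)[O-])[C@@H]([C@@H](O[Si](C)(C)C(C)(C)C)C1)C(=O)C(C)C | intermediate (not isolated)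
18 | (1R,2S,3R,3aS,4S,8aR)-4-{[tert-butyl(dimethyl)silyl]oxy}-6,8a-dimethyl-2-nitro-3-(propan-2-yl)-1,2,3,3a,4,5,8,8a-octahydroazulene-1,3-diol (key-step product) | CC1=CC[C@]2(C)[C@@H]([C@@H](O[Si](C)(C)C(C)(C)C)C1)[C@](O)(C(C)C)[C@@H]([N+](=O)[O-])[C@@H]2O | intermediate
19 | (1S,3R,3aS,4S,8aR)-4-{[tert-butyl(dimethyl)silyl]oxy}-6,8a-dimethyl-3-(propan-2-yl)-1,2,3,3a,4,5,8,8a-octahydroazulene-1,3-diol | CC1=CC[C@]2(C)[C@@H]([C@@H](O[Si](C)(C)C(C)(C)C)C1)[C@](O)(C(C)C)C[C@@H]2O | intermediate
20 | (1S,3R,3aS,4S,8aR)-4-{[tert-butyl(dimethyl)silyl]oxy}-3-hydroxy-6,8a-dimethyl-3-(propan-2-yl)-1,2,3,3a,4,5,8,8a-octahydroazulen-1-yl acetate | CC1=CC[C@]2(C)[C@@H]([C@@H](O[Si](C)(C)C(C)(C)C)C1)[C@](O)(C(C)C)C[C@@H]2OC(C)=O | intermediate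
21 | (1S,3R,3aS,4S,8aR)-3,4-dihydroxy-6,8a-dimethyl-3-(propan-2-yl)-1,2,3,3a,4,5,8,8a-octahydroazulen-1-yl acetate | CC1=CC[C@]2(C)[C@@H]([C@@H](O)C1)[C@](O)(C(C)C)C[C@@H]2OC(C)=O | intermediate
22 | 4-acetoxybenzoic acid | CC(=O)Oc1ccc(cc1)C(O)=O | starting material
23 | (1S,3R,3aS,4S,8aR)-1-(acetyloxy)-3-hydroxy-6,8a-dimethyl-3-(propan-2-yl)-1,2,3,3a,4,5,8,8a-octahydroazulen-4-yl 4-(acetyloxy)benzoate | CC1=CC[C@]2(C)[C@@H]([C@@H](OC(=O)c3ccc(OC(C)=O)cc3)C1)[C@](O)(C(C)C)C[C@@H]2OC(C)=O | intermediate
24 | (1S,3R,3aS,4S,8aR)-1,3-dihydroxy-6,8a-dimethyl-3-(propan-2-yl)-1,2,3,3a,4,5,8,8a-octahydroazulen-4-yl 4-hydroxybenzoate | CC1=CC[C@]2(C)[C@@H]([C@@H](OC(=O)c3ccc(O)cc3)C1)[C@](O)(C(C)C)C[C@@H]2O | target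

**Total step count:** 17. **Longest linear sequence:** 17 steps (from 1 and 2 to 24).

**Steps most likely to fail**

Step 12 (Proposed new method). The sequence may stop at the open-chain nitro alcohol, because ring closure onto the hindered ketone is reversible and may be unfavourable; enolisation toward C5 with loss of the C6 silyloxy group may also compete. The fallback uses a sulfone as the one-carbon bis-nucleophile and sets out from 15. Lithiated methyl phenyl sulfone (PhSO2CH3, n-BuLi, THF, −78 °C) should add only to the aldehyde and give the hydroxy sulfone F1. A second deprotonation (LiN(iPr)2, 2.2 equiv, THF, −78 → 0 °C) should generate the sulfonyl-stabilised carbanion, which adds intramolecularly to the ketone under equilibrating conditions and gives the sulfonyl diol F2. Reductive desulfonylation (Na(Hg), Na2HPO4, MeOH, −20 °C) then removes the sulfonyl group, and the route is rejoined at 19.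

Step 13. C–N homolysis of an unactivated secondary nitro group is slow, so conversion may be incomplete and thermal ring opening by retro-nitroaldol cleavage may compete at 110 °C. The fallback activates the nitro group first and sets out from 18. Dess–Martin oxidation of the C2 hydroxyl (CH2Cl2, NaHCO3, 0 °C) should give the α-nitro ketone F3, whose nitro group should be removed by Bu3SnH and AIBN already at 80 °C in benzene to give the hydroxy ketone F4. Reduction with Me4NBH(OAc)3 (AcOH, MeCN, −20 °C), in which the C4 hydroxyl delivers hydride to its own face, should give the anti-1,3-diol and rejoin the route at 19. This detour would also converge a C2 epimer formed in step 12.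

Step 5. Facial selectivity may be poor if the reagent and the C5 stereocentre are mismatched, and the lactone acyl group may migrate to the new hydroxyl during work-up. The fallback replaces reagent-controlled C–C bond formation by a reagent-controlled ketone reduction and sets out from 8. An indium-mediated Barbier reaction (3-bromo-2-methylpropene, In, THF/H2O, 23 °C) should give 9 together with the C6-epimeric alcohol F5. Dess–Martin oxidation of the mixture should give the ketone F6. Corey–Bakshi–Shibata reduction ((R)-2-methyl-CBS-oxazaborolidine, BH3·SMe2, THF, −30 °C) should then set C6 as S, and the route is rejoined at 9.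

**Further compounds**

F1 | step 12 | hydroxy sulfone, 1-[(1S,2R,7S)-7-{[tert-butyl(dimethyl)silyl]oxy}-2-[(1R)-1-hydroxy-2-(phenylsulfonyl)ethyl]-2,5-dimethylcyclohept-4-en-1-yl]-2-methylpropan-1-one | CC1=CC[C@@](C)([C@@H](O)CS(=O)(=O)c2ccccc2)[C@@H]([C@@H](O[Si](C)(C)C(C)(C)C)C1)C(=O)C(C)C
F2 | step 12 | sulfonyl diol, (1R,2S,3R,3aS,4S,8aR)-4-{[tert-butyl(dimethyl)silyl]oxy}-6,8a-dimethyl-2-(phenylsulfonyl)-3-(propan-2-yl)-1,2,3,3a,4,5,8,8a-octahydroazulene-1,3-diol | CC1=CC[C@]2(C)[C@@H]([C@@H](O[Si](C)(C)C(C)(C)C)C1)[C@](O)(C(C)C)[C@@H](S(=O)(=O)c3ccccc3)[C@@H]2O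
F3 | step 13 | α-nitro ketone, (3R,3aS,4S,8aR)-4-{[tert-butyl(dimethyl)silyl]oxy}-3-hydroxy-6,8a-dimethyl-2-nitro-3-(propan-2-yl)-2,3,3a,4,5,8-hexahydroazulen-1(8aH)-one (C3 epimers) | CC1=CC[C@]2(C)[C@@H]([C@@H](O[Si](C)(C)C(C)(C)C)C1)[C@](O)(C(C)C)C([N+](=O)[O-])C2=O
F4 | step 13 | hydroxy ketone, (3R,3aS,4S,8aR)-4-{[tert-butyl(dimethyl)silyl]oxy}-3-hydroxy-6,8a-dimethyl-3-(propan-2-yl)-2,3,3a,4,5,8-hexahydroazulen-1(8aH)-one | CC1=CC[C@]2(C)[C@@H]([C@@H](O[Si](C)(C)C(C)(C)C)C1)[C@](O)(C(C)C)CC2=O
F5 | step 5 | C6-epimeric alcohol, (4S,5S)-4-[(1R)-1-hydroxy-3-methylbut-3-en-1-yl]-5-(propan-2-yl)oxolan-2-one | O=C1C[C@@H]([C@H](O)CC(C)=C)[C@H](C(C)C)O1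
F6 | step 5 | ketone, (4R,5S)-4-(3-methylbut-3-enoyl)-5-(propan-2-yl)oxolan-2-one | O=C1C[C@@H](C(=O)CC(C)=C)[C@H](C(C)C)O1
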